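**Retrosynthetic overview**
1. The angelate is attached last; the C8 oxygen is carried through the route as a TEMPO ether and freed by N–O cleavage just before.
2. Key step: one double ring-closing metathesis of a pentaene closes the spiro-cyclohexene (CH=C(R)) and the C4=C5 alkene of the furanone-bridged nine-membered ring (the ten-membered carbocycle).
3. The pentaene comes from a cis-α-methylene lactone by conjugate allylation, then enolate alkylation with a 2-substituted allyl bromide on the convex face (sets C11 and places R 1,3 to the spiro carbon, which a myrcene Diels–Alder would not).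
4. The lactone (C6, C7) comes from an indium Barbier allylation/lactonisation of an allyl bromide with crotonaldehyde; the bromide comes from a 2-methyl-3(2H)-furanone by Michael addition to acrolein (C10), α-oxyamination (C8), Morita–Baylis–Hillman reaction and bromination.
5. Ring order: furanone (step 1), γ-lactone (step 6), then cyclohexene and nine-membered ring together (step 11).

Assumption: the SMILES is taken literally: 4Z; 6S,7R,8R,10R,11S (cis-fused lactone); R on the cyclohexene carbon 1,3 to the spiro centre; locants are germacrane-type (C1 furanone C=O, C3 furanone C–O, C4=C5, C6 lactone O–CH, C7, C8 O–CH, C9 CH2, C10 quaternary C–O, C11 spiro carbon, C12 lactone C=O, C13 the ring CH2 on C11 not next to C(R)).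

Abbreviations in names: Fur = (2R)-2-methyl-3-oxo-5-(prop-1-en-2-yl)-2,3-dihydrofuran-2-yl; TMPO = (2,2,6,6-tetramethylpiperidin-1-yl)oxy; R = 4-methylpent-3-en-1-yl; Core = (4Z)-1-oxo-3,10-epoxygermacra-2,4-dien-12,6-olide whose C11 is the spiro atom of a 3-R-cyclohex-3-ene (ring C11–CH2–C(R)=CH–CH2–C13H2).

**Step 1**
Reactants: 1 2-methylbut-1-en-3-yne; 2 N,N-dimethyl-2-hydroxypropanamide (racemic)
Product: 6 2-methyl-5-(prop-1-en-2-yl)furan-3(2H)-one (racemic), via lithium acetylide 3 (not isolated), via hydroxy ynone 4 (not isolated), via enaminone 5 (not isolated)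
Conditions: 1 (2.2 equiv), nBuLi (2.1 equiv), THF, −78 °C; 2 (1 equiv), −78 → 0 °C; MeOH, rt, 2 h; 2 M HCl to pH 1, rt
Reagents that add atoms: none
Why: Acetylide acylation of a tertiary amide (the chelated tetrahedral alkoxide prevents over-addition) followed by the amine-mediated γ-hydroxy-ynone to 3(2H)-furanone cyclisation, in which the Me2NH set free adds to ynone 4 to give enaminone 5, whose hydroxyl closes onto the β-carbon under acid with loss of Me2NH; C2 is racemic here and is re-set in step 2.

**Step 2**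
Reactants: 6 2-methyl-5-(prop-1-en-2-yl)furan-3(2H)-one (racemic); 7 prop-2-enal
Product: 8 3-Fur-propanal
Conditions: 7 (3 equiv), 9-O-(9-phenanthryl)cupreine or 9-O-(9-phenanthryl)cupreidine (10 mol %; the pseudo-enantiomer that gives the (R)-aldehyde), CH2Cl2, −30 °C, 48 h
Reagents that add atoms: none
Why: Proposed new method: asymmetric Michael addition in which the quinuclidine nitrogen deprotonates the acidic C2–H (the enolate is an aromatic 3-furanolate) while the 6'-OH hydrogen-bonds acrolein, so the chiral ion pair delivers the enal to one face of C2 and creates the quaternary (R) centre (C10), C-attack at C2 being favoured because it restores the vinylogous ester; closest known reaction type: cinchona-alkaloid-catalysed Michael additions of α-substituted β-keto esters and 2-substituted benzofuran-3(2H)-ones to acrolein and enones.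

**Step 3**
Reactants: 8 3-Fur-propanal
Product: 9 (2R)-3-Fur-2-TMPO-propanal
Conditions: TEMPO (1.5 equiv), CuCl2·2H2O (10 mol %), (5R)-5-benzyl-2,2,3-trimethylimidazolidin-4-one·TFA (20 mol %; antipode if the sense proves opposite), air, acetone, −10 °C; used crude
Reagents that add atoms: TEMPO, CC1(C)CCCC(C)(C)N1[O]
Why: Enamine-mediated α-oxyamination of the aldehyde with TEMPO (copper co-catalysed, air as terminal oxidant), in which the imidazolidinone enamine is attacked on the face left open by the benzyl group, so C8 (R) is set by the catalyst independently of the remote C10 centre.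

**Step 4**
Reactants: 9 (2R)-3-Fur-2-TMPO-propanal; 10 methyl prop-2-enoate
Product: 11 methyl (4R)-5-Fur-3-hydroxy-2-methylidene-4-TMPO-pentanoate (C3 epimers)
Conditions: 10 (10 equiv, neat), DABCO (1 equiv), MeOH (2 equiv), rt, 4 d
Reagents that add atoms: none
Why: Morita–Baylis–Hillman reaction, helped by the activating α-oxygen substituent; the new carbinol centre is formed as a mixture and is erased in step 5.

**Step 5**
Reactants: 11 methyl (4R)-5-Fur-3-hydroxy-2-methylidene-4-TMPO-pentanoate (C3 epimers)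
Product: 12 methyl (2Z,4R)-2-(bromomethyl)-5-Fur-4-TMPO-pent-2-enoate
Conditions: PBr3 (0.4 equiv), Et2O, −10 → 0 °C
Reagents that add atoms: phosphorus tribromide, BrP(Br)Br
Why: SN2' bromination of the Baylis–Hillman alcohol with allylic transposition gives the conjugated trisubstituted enoate with the thermodynamically preferred Z geometry, and C8 is not touched.

**Step 6**
Reactants: 12 methyl (2Z,4R)-2-(bromomethyl)-5-Fur-4-TMPO-pent-2-enoate; 13 (2E)-but-2-enal
Product: 15 (4S,5S)-4-[(1R)-2-Fur-1-TMPO-ethyl]-3-methylidene-5-[(1E)-prop-1-en-1-yl]oxolan-2-one, via hydroxy ester 14 (not isolated)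
Conditions: 13 (3 equiv), In powder (1.5 equiv), THF/H2O 1:1, rt; then p-TsOH·H2O (cat.), CH2Cl2, rt
Reagents that add atoms: none
Why: Indium-mediated Barbier allylation through a closed six-membered transition state in which the C8 substituent (cis to the CH2–In carbon) is axial gives the syn adduct, the aldehyde adding to the alkene face anti to the C8–C9 bond while C8–H eclipses the alkene (A(1,3) strain) and the TMPO group points outwards, which sets C7 (3S in 14) and C6 (4S in 14), and acid then closes the cis-fused lactone.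

**Step 7**
Reactants: 15 (4S,5S)-4-[(1R)-2-Fur-1-TMPO-ethyl]-3-methylidene-5-[(1E)-prop-1-en-1-yl]oxolan-2-one
Product: 17 (4S,5S)-3-(but-3-en-1-yl)-4-[(1R)-2-Fur-1-TMPO-ethyl]-5-[(1E)-prop-1-en-1-yl]oxolan-2-one (C3 epimers), via silyl ketene acetal 16 (not isolated)
Conditions: allylMgBr (1.5 equiv), CuBr·SMe2 (1.5 equiv), LiCl (1.5 equiv), Me3SiCl (3 equiv), THF, −78 °C; 1 M HCl work-up
Reagents that add atoms: allylmagnesium bromide, C=CC[Mg]Br
Why: Conjugate addition of an allylcopper reagent activated by Me3SiCl to the exocyclic methylene lactone, by far the most reactive acceptor (the vinylogous-ester furanone is inert to the non-basic organocopper), with hydrolysis of the silyl ketene acetal on work-up; the C3 epimers converge in step 10.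

**Step 8**
Reactants: 18 2-methylprop-2-en-1-ol; 19 1-bromo-3-methylbut-2-ene
Product: 21 6-methyl-2-methylidenehept-5-en-1-ol, via dilithio alkoxide 20 (not isolated)
Conditions: nBuLi (2.2 equiv), TMEDA, Et2O, 0 °C → rt; 19, −78 °C → rt; H2O
Reagents that add atoms: none
Why: Alkoxide-directed allylic lithiation of methallyl alcohol gives a dianion whose carbon terminus alkylates prenyl bromide at its primary carbon (SN2); no stereocentre is formed.

**Step 9**
Reactants: 21 6-methyl-2-methylidenehept-5-en-1-ol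
Product: 22 2-(bromomethyl)-6-methylhepta-1,5-diene
Conditions: PBr3 (0.4 equiv), pyridine (cat.), Et2O, −10 °C
Reagents that add atoms: phosphorus tribromide, BrP(Br)Br
Why: Conversion of the primary allylic alcohol into the bromide with PBr3 (SN2, and SN2' attack gives the same compound); no stereocentre is formed.

**Step 10**
Reactants: 17 (4S,5S)-3-(but-3-en-1-yl)-4-[(1R)-2-Fur-1-TMPO-ethyl]-5-[(1E)-prop-1-en-1-yl]oxolan-2-one (C3 epimers); 22 2-(bromomethyl)-6-methylhepta-1,5-diene
Product: 24 (3S,4S,5S)-3-(but-3-en-1-yl)-4-[(1R)-2-Fur-1-TMPO-ethyl]-3-(6-methyl-2-methylidenehept-5-en-1-yl)-5-[(1E)-prop-1-en-1-yl]oxolan-2-one, via lithium enolate 23 (not isolated)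
Conditions: LiN(SiMe3)2 (1.1 equiv), THF, −78 °C; 22 (1.5 equiv), DMPU, −78 → −30 °C
Reagents that add atoms: none
Why: Alkylation of the lactone lithium enolate with a reactive allylic bromide, the electrophile entering on the convex face anti to the cis-disposed C4 and C5 substituents, which sets the quaternary centre (3S, C11) with the butenyl arm on the hindered face.

**Step 11**
Reactants: 24 (3S,4S,5S)-3-(but-3-en-1-yl)-4-[(1R)-2-Fur-1-TMPO-ethyl]-3-(6-methyl-2-methylidenehept-5-en-1-yl)-5-[(1E)-prop-1-en-1-yl]oxolan-2-one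
Product: 26 (6S,7S,8R,10R,11S)-8-TMPO-Core, via spirocyclohexene 25 (not isolated)
Conditions: second-generation Hoveyda–Grubbs catalyst (2 × 10 mol %), toluene (1 mM), 40 °C, 2 h, then 100 °C, 12 h, argon sparge
Reagents that add atoms: none
Why: Double ring-closing metathesis in which the ruthenium alkylidene loads on the only monosubstituted alkene (butenyl) and closes onto the 1,1-disubstituted alkene of the neighbouring arm (six-membered ring, Thorpe–Ingold assisted, no new stereocentre) to give 25, after which metathesis between the propenyl and furanone isopropenyl groups closes the nine-membered oxa-bridged ring, a closure known for eremantholide-type furanone-bridged rings, the C4=C5 alkene being necessarily Z (cis in the ring).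

**Step 12**
Reactants: 26 (6S,7S,8R,10R,11S)-8-TMPO-Core
Product: 27 (6S,7R,8R,10R,11S)-8-hydroxy-Core
Conditions: Zn dust (10 equiv), AcOH/THF/H2O 3:1:1, 50 °C
Reagents that add atoms: none
Why: Reductive N–O cleavage of the TEMPO-derived alkoxyamine by zinc in acetic acid frees the C8 hydroxyl with retention, while the alkenes, the vinylogous ester and the lactone are not reduced under these conditions (the change of the C7 descriptor from S to R is a CIP effect only).

**Step 13**
Reactants: 27 (6S,7R,8R,10R,11S)-8-hydroxy-Core; 28 (2Z)-2-methylbut-2-enoic acid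
Product: 30 (6S,7R,8R,10R,11S)-8-[(2Z)-2-methylbut-2-enoyloxy]-Core, via mixed anhydride 29 (not isolated)
Conditions: 28 (3 equiv), 2,4,6-trichlorobenzoyl chloride (3 equiv), Et3N (3.3 equiv), toluene, rt, 2 h; then 27, 75 °C
Reagents that add atoms: none
Why: Yamaguchi-type esterification through the mixed anhydride acylates the secondary alcohol without DMAP, which avoids base-induced Z to E isomerisation of the angelate, and no stereocentre is changed.

**Compound list**
1 | 2-methylbut-1-en-3-yne | C=C(C)C#C | starting material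
2 | N,N-dimethyl-2-hydroxypropanamide (racemic) | CC(O)C(=O)N(C)C | starting material
3 | (3-methylbut-3-en-1-yn-1-yl)lithium | [Li]C#CC(C)=C | intermediate
4 | 2-hydroxy-6-methylhept-6-en-4-yn-3-one (racemic) | CC(O)C(=O)C#CC(C)=C | intermediate
5 | 5-(dimethylamino)-2-hydroxy-6-methylhepta-4,6-dien-3-one (racemic, alkene isomers) | CC(O)C(=O)C=C(N(C)C)C(C)=C | intermediate
6 | 2-methyl-5-(prop-1-en-2-yl)furan-3(2H)-one (racemic) | CC1OC(=CC1=O)C(C)=C | intermediate
7 | prop-2-enal | C=CC=O | starting material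
8 | 3-Fur-propanal | O=CCC[C@@]1(C)OC(=CC1=O)C(C)=C | intermediate
9 | (2R)-3-Fur-2-TMPO-propanal | O=C[C@H](ON1C(C)(C)CCCC1(C)C)C[C@@]2(C)OC(=CC2=O)C(C)=C | intermediate
10 | methyl prop-2-enoate | C=CC(=O)OC | starting material
11 | methyl (4R)-5-Fur-3-hydroxy-2-methylidene-4-TMPO-pentanoate (C3 epimers) | COC(=O)C(=C)C(O)[C@H](ON1C(C)(C)CCCC1(C)C)C[C@@]2(C)OC(=CC2=O)C(C)=C | intermediate
12 | methyl (2Z,4R)-2-(bromomethyl)-5-Fur-4-TMPO-pent-2-enoate | COC(=O)/C(CBr)=C/[C@H](ON1C(C)(C)CCCC1(C)C)C[C@@]2(C)OC(=CC2=O)C(C)=C | intermediate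
13 | (2E)-but-2-enal | C/C=C/C=O | starting material
14 | methyl (3S,4S,5E)-3-[(1R)-2-Fur-1-TMPO-ethyl]-4-hydroxy-2-methylidenehept-5-enoate | COC(=O)C(=C)[C@@H]([C@@H](O)/C=C/C)[C@H](ON1C(C)(C)CCCC1(C)C)C[C@@]2(C)OC(=CC2=O)C(C)=C | intermediate
15 | (4S,5S)-4-[(1R)-2-Fur-1-TMPO-ethyl]-3-methylidene-5-[(1E)-prop-1-en-1-yl]oxolan-2-one | C/C=C/[C@@H]1OC(=O)C(=C)[C@@H]1[C@H](ON2C(C)(C)CCCC2(C)C)C[C@@]3(C)OC(=CC3=O)C(C)=C | intermediate
16 | (4S,5S)-3-(but-3-en-1-yl)-4-[(1R)-2-Fur-1-TMPO-ethyl]-5-[(1E)-prop-1-en-1-yl]-2-(trimethylsilyloxy)-4,5-dihydrofuran | C/C=C/[C@@H]1OC(O[Si](C)(C)C)=C(CCC=C)[C@@H]1[C@H](ON2C(C)(C)CCCC2(C)C)C[C@@]3(C)OC(=CC3=O)C(C)=C | intermediate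
17 | (4S,5S)-3-(but-3-en-1-yl)-4-[(1R)-2-Fur-1-TMPO-ethyl]-5-[(1E)-prop-1-en-1-yl]oxolan-2-one (C3 epimers) | C/C=C/[C@@H]1OC(=O)C(CCC=C)[C@@H]1[C@H](ON2C(C)(C)CCCC2(C)C)C[C@@]3(C)OC(=CC3=O)C(C)=C | intermediate
18 | 2-methylprop-2-en-1-ol | CC(=C)CO | starting material
19 | 1-bromo-3-methylbut-2-ene | CC(C)=CCBr | starting material
20 | lithium 2-(lithiomethyl)prop-2-en-1-olate | [Li]CC(=C)CO[Li] | intermediate
21 | 6-methyl-2-methylidenehept-5-en-1-ol | OCC(=C)CCC=C(C)C | intermediate
22 | 2-(bromomethyl)-6-methylhepta-1,5-diene | BrCC(=C)CCC=C(C)C | intermediate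
23 | lithium enolate of 17 (2-lithiooxy-4,5-dihydrofuran) | C/C=C/[C@@H]1OC(O[Li])=C(CCC=C)[C@@H]1[C@H](ON2C(C)(C)CCCC2(C)C)C[C@@]3(C)OC(=CC3=O)C(C)=C | intermediate
24 | (3S,4S,5S)-3-(but-3-en-1-yl)-4-[(1R)-2-Fur-1-TMPO-ethyl]-3-(6-methyl-2-methylidenehept-5-en-1-yl)-5-[(1E)-prop-1-en-1-yl]oxolan-2-one | C/C=C/[C@@H]1OC(=O)[C@](CC(=C)CCC=C(C)C)(CCC=C)[C@@H]1[C@H](ON2C(C)(C)CCCC2(C)C)C[C@@]3(C)OC(=CC3=O)C(C)=C | intermediate
25 | (3S,4S,5S)-4-[(1R)-2-Fur-1-TMPO-ethyl]-7-R-3-[(1E)-prop-1-en-1-yl]-2-oxaspiro[4.5]dec-7-en-1-one | C/C=C/[C@@H]1OC(=O)[C@]2(CCC=C(CCC=C(C)C)C2)[C@@H]1[C@H](ON3C(C)(C)CCCC3(C)C)C[C@@]4(C)OC(=CC4=O)C(C)=C | intermediate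
26 | (6S,7S,8R,10R,11S)-8-TMPO-Core (7S by CIP only; same geometry as 7R in 27 and 30) | CC1(C)CCCC(C)(C)N1O[C@@H]2C[C@@]3(C)OC(=CC3=O)/C(C)=C\[C@@H]3OC(=O)[C@]4(CCC=C(CCC=C(C)C)C4)[C@@H]32 | intermediate
27 | (6S,7R,8R,10R,11S)-8-hydroxy-Core | O[C@@H]1C[C@@]2(C)OC(=CC2=O)/C(C)=C\[C@@H]2OC(=O)[C@]3(CCC=C(CCC=C(C)C)C3)[C@@H]21 | intermediate
28 | (2Z)-2-methylbut-2-enoic acid (angelic acid) | C/C=C(/C)C(=O)O | starting material
29 | (2Z)-2-methylbut-2-enoic 2,4,6-trichlorobenzoic anhydride | C/C=C(/C)C(=O)OC(=O)c1c(Cl)cc(Cl)cc1Cl | intermediate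
30 | (6S,7R,8R,10R,11S)-8-[(2Z)-2-methylbut-2-enoyloxy]-Core | C/C=C(/C)C(=O)O[C@@H]1C[C@@]2(C)OC(=CC2=O)/C(C)=C\[C@@H]2OC(=O)[C@]3(CCC=C(CCC=C(C)C)C3)[C@@H]21 | target

**Step count**
Total: 13 steps. Longest linear sequence: 11 steps (steps 1–7 and 10–13); steps 8 and 9 make bromide 22.

**Steps most likely to fail, with fallbacks**

Step 11 (double ring-closing metathesis). The nine-membered ring may not close once the spiro ring crowds C5, or the butenyl alkylidene may close a bridged seven-membered ring onto the propenyl group instead. The fallback makes the two rings in separate operations and in the opposite order. It sets out from lactone 15: metathesis between its propenyl and isopropenyl groups, the only pair that can close a ring in this triene (second-generation Hoveyda–Grubbs catalyst, toluene, 100 °C), gives the macrocyclic α-methylene lactone F1. Conjugate allylation as in step 7 gives, by way of the silyl ketene acetal F2, the butenyl lactone F3. LiN(SiMe3)2 then gives the lithium enolate F4, which is alkylated with 22 on the convex face to the diene F5. A six-ring metathesis (second-generation Grubbs catalyst, CH2Cl2, 40 °C), now without a competing pairing, comes back to the route at 26.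

Step 6 (Barbier allylation). Two stereocentres depend on substrate control, and 1,4-elimination of the γ-oxygenated allylmetal is a further risk. The fallback is a reagent-controlled allylboration. It sets out from bromide 12: B2pin2 and Pd2(dba)3 (cat.) in THF give the allylboronate F6 with the alkene geometry kept. Its addition to 13 under a chiral BINOL-derived phosphoric acid (TRIP, 5 mol %, toluene, −30 °C) runs through a closed chair transition state (syn from this geometry), with the catalyst choosing the aldehyde face. Aqueous work-up comes back to the route at hydroxy ester 14.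

Step 2 (Michael addition). The furanone is untested as a Michael donor, so both the enantioselectivity and the C2 versus O or C4 selectivity are unproven. The fallback is a palladium-catalysed decarboxylative asymmetric allylic alkylation. It sets out from furanone 6: KN(SiMe3)2 and allyl chloroformate (THF, −78 °C) give the allyl enol carbonate F7. Pd2(dba)3 and (R)-tBu-PHOX in toluene then give the (R)-2-allyl furanone F8. An aldehyde-selective Wacker oxidation of the terminal alkene (PdCl2(PhCN)2, CuCl2·2H2O, AgNO2, tBuOH/MeNO2, O2) comes back to the route at aldehyde 8.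

**Further compounds**
F1 | step 11 | (4Z,6S,7S,8R,10R)-8-TMPO-1-oxo-3,10-epoxygermacra-2,4,11(13)-trien-12,6-olide | CC1(C)CCCC(C)(C)N1O[C@@H]2C[C@@]3(C)OC(=CC3=O)/C(C)=C\[C@@H]3OC(=O)C(=C)[C@@H]32
F2 | step 11 | trimethylsilyl ketene acetal of F3 | CC1(C)CCCC(C)(C)N1O[C@@H]2C[C@@]3(C)OC(=CC3=O)/C(C)=C\[C@@H]3OC(O[Si](C)(C)C)=C(CCC=C)[C@@H]32
F3 | step 11 | 13-(prop-2-en-1-yl)-11,13-dihydro derivative of F1 (C11 epimers) | CC1(C)CCCC(C)(C)N1O[C@@H]2C[C@@]3(C)OC(=CC3=O)/C(C)=C\[C@@H]3OC(=O)C(CCC=C)[C@@H]32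
F4 | step 11 | lithium enolate of F3 | CC1(C)CCCC(C)(C)N1O[C@@H]2C[C@@]3(C)OC(=CC3=O)/C(C)=C\[C@@H]3OC(O[Li])=C(CCC=C)[C@@H]32
F5 | step 11 | (11S)-11-(6-methyl-2-methylidenehept-5-en-1-yl) derivative of F3 | CC1(C)CCCC(C)(C)N1O[C@@H]2C[C@@]3(C)OC(=CC3=O)/C(C)=C\[C@@H]3OC(=O)[C@](CC(=C)CCC=C(C)C)(CCC=C)[C@@H]32
F6 | step 6 | methyl (2E,4R)-5-Fur-2-[(4,4,5,5-tetramethyl-1,3,2-dioxaborolan-2-yl)methyl]-4-TMPO-pent-2-enoate | COC(=O)/C(CB1OC(C)(C)C(C)(C)O1)=C/[C@H](ON2C(C)(C)CCCC2(C)C)C[C@@]3(C)OC(=CC3=O)C(C)=C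
F7 | step 2 | 2-methyl-5-(prop-1-en-2-yl)furan-3-yl prop-2-en-1-yl carbonate | C=CCOC(=O)Oc1cc(C(C)=C)oc1C
F8 | step 2 | (2R)-2-methyl-2-(prop-2-en-1-yl)-5-(prop-1-en-2-yl)furan-3(2H)-one | C=CC[C@@]1(C)OC(=CC1=O)C(C)=C
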